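**Retrosynthetic overview**
- The plan rests on ring B, a pentasubstituted benzene: C1' bonded to C3, oxygens on C2', C3' and C4', prenyl on C5', hydrogen only on C6'. This pattern maps onto a 1,1,2,3-tetraoxygenated 4-alkyl diene plus an acyl alkyne.
- Ring C is opened last at C3–C4 (asymmetric carbene-catalysed aldehyde–ketone benzoin) and at the C2–O1 ether (Williamson), giving a ring-B bromoacetyl arene and a ring-A salicylaldehyde.
- Ring B is opened at C1'–C2' and C5'–C6' by a [4+2] benzannulation of vinylketene silyl acetal 7 with but-3-yn-2-one 8, aromatised by loss of methanol.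
- Diene 7 comes in four steps from methyl glycolate and 5-methylhex-4-enoic acid (MOM ether, enolate acylation, O-methylation, γ-deprotonation/silylation).
- Ring order: ring B is built (step 5), ring A is bought, ring C is closed (step 10).

Key step: step 5

Assumption: the (5aS,10bR) antipode of the aminoindanol triazolium salt is taken to direct the Breslow intermediate to the Re face of the ketone, which gives (3S). If a test cyclisation shows the opposite sense, the (5aR,10bS) salt is used instead. 5-Methylhex-4-enoic acid is taken as a catalogue building block.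

**Step 1**
Reactants: 1 methyl glycolate
Product: 2 methyl 2-(methoxymethoxy)acetate
Conditions: MOMCl, i-Pr2NEt, CH2Cl2, 0 °C → rt
Reagents that add atoms: chloromethyl methyl ether, COCCl
Why: Standard MOM etherification of a primary alcohol (alkylation through the methoxymethyl oxocarbenium ion under amine base); the methyl ester is inert.

**Step 2**
Reactants: 3 5-methylhex-4-enoic acid; 2 methyl 2-(methoxymethoxy)acetate
Product: 5 methyl 2-(methoxymethoxy)-7-methyl-3-oxooct-6-enoate, via acid chloride 4 (not isolated)
Conditions: (COCl)2, cat. DMF, CH2Cl2, 0 °C → rt, evaporate; then lithium enolate of 2 [2.2 equiv, LiN(SiMe3)2, THF, −78 °C], −78 °C; aq NH4Cl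
Reagents that add atoms: none
Why: Crossed Claisen-type C-acylation of the preformed, chelated lithium enolate of an α-alkoxy ester by an acid chloride should give the racemic β-keto ester, the second equivalent of enolate taking up the acidic C2–H of the product while the trisubstituted alkene is a spectator.

**Step 3**
Reactants: 5 methyl 2-(methoxymethoxy)-7-methyl-3-oxooct-6-enoate
Product: 6 methyl 3-methoxy-2-(methoxymethoxy)-7-methylocta-2,6-dienoate
Conditions: KN(SiMe3)2, THF/DMPU, −78 °C; then Me2SO4, −78 → 0 °C
Reagents that add atoms: dimethyl sulfate, COS(=O)(=O)OC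
Why: O-alkylation of an ambident β-keto ester enolate: the dissociated potassium enolate meets the hard sulfate electrophile at oxygen, C-methylation at the fully substituted C2 is disfavoured, and either geometry of the enol ether is usable because C2=C3 becomes the single bond of the diene.

**Step 4**
Reactants: 6 methyl 3-methoxy-2-(methoxymethoxy)-7-methylocta-2,6-dienoate
Product: 7 (3Z)-1,3-dimethoxy-2-(methoxymethoxy)-7-methyl-1-(trimethylsilyloxy)octa-1,3,6-triene
Conditions: LiN(i-Pr)2, THF, −78 °C; then Me3SiCl, −78 °C → rt; pentane, filter, use crude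
Reagents that add atoms: chlorotrimethylsilane, C[Si](C)(C)Cl
Why: Kinetic γ-deprotonation of a β-alkoxy enoate followed by O-silylation of the dienolate is the standard preparation of Brassard-type vinylketene silyl acetals, and the alkyl chain is expected to settle anti to C2 on the new C3=C4 bond to avoid allylic strain.

**Step 5**
Reactants: 7 (3Z)-1,3-dimethoxy-2-(methoxymethoxy)-7-methyl-1-(trimethylsilyloxy)octa-1,3,6-triene; 8 but-3-yn-2-one
Product: 10 1-[2-hydroxy-4-methoxy-3-(methoxymethoxy)-5-(3-methylbut-2-enyl)phenyl]ethanone, via cyclohexadiene adduct 9 (not isolated)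
Conditions: 8 (1.5 equiv), toluene, 0 → 50 °C; then 0.1 M aq HCl, THF, 0 °C
Reagents that add atoms: none
Why: The electron-rich diene and the electron-poor ynone should combine in a normal-demand [4+2] cycloaddition that is concerted but strongly asynchronous, the limiting Mukaiyama–Michael/ring-closure pathway leading to the same adduct 9. The closest known reaction is the benzannulation of Brassard- and Danishefsky-type silyloxydienes with acetylenic ketones and esters. Ring B is closed by this intermolecular cycloaddition, which forms C5'–C6' (diene C4 to the alkyne CH) and C1'–C2' (ketene acetal carbon to the acyl-bearing alkyne carbon), and no stereocentre remains because the sp3 carbons of 9 are lost on aromatisation. On dilute acid work-up the silyl ketal at the future C2' is cleaved at silicon first and the hemiketal expels methanol, so the dienone tautomerises to the arene with a free C2' phenol hydrogen-bonded to the acetyl group, while the C3' MOM ether and the C4' methyl ether are carried through. The step needs regio- and chemoselectivity: the push of the C1 and C3 oxygens makes the prenyl-bearing terminus C4 nucleophilic, the carbonyl makes the unsubstituted alkyne carbon electrophilic, and the isolated electron-rich alkene of the side chain cannot compete as a dienophile.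

**Step 6**
Reactants: 10 1-[2-hydroxy-4-methoxy-3-(methoxymethoxy)-5-(3-methylbut-2-enyl)phenyl]ethanone
Product: 11 1-[4-methoxy-2,3-bis(methoxymethoxy)-5-(3-methylbut-2-enyl)phenyl]ethanone
Conditions: NaH (1.05 equiv), DMF, 0 °C; then MOMCl, 0 °C → rt
Reagents that add atoms: chloromethyl methyl ether, COCCl
Why: Williamson-type O-alkylation of the sodium phenoxide; full deprotonation overcomes the hydrogen bond of the C2' phenol to the acetyl carbonyl, and the phenol is far more acidic than the methyl ketone.

**Step 7**
Reactants: 11 1-[4-methoxy-2,3-bis(methoxymethoxy)-5-(3-methylbut-2-enyl)phenyl]ethanone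
Product: 13 2-bromo-1-[4-methoxy-2,3-bis(methoxymethoxy)-5-(3-methylbut-2-enyl)phenyl]ethanone, via silyl enol ether 12 (not isolated)
Conditions: LiN(SiMe3)2, Me3SiCl, THF, −78 °C; then NBS, THF, −78 °C
Reagents that add atoms: N-bromosuccinimide, O=C1CCC(=O)N1Br
Why: Regiospecific α-bromination of a ketone through its silyl enol ether: the kinetic enolate of the methyl ketone is trapped on oxygen and the enol ether should react with NBS at −78 °C much faster than the prenyl alkene or the arene, with no free bromine or acid present.

**Step 8**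
Reactants: 14 2,4-dihydroxybenzaldehyde
Product: 15 2-hydroxy-4-(methoxymethoxy)benzaldehyde
Conditions: MOMCl (1.05 equiv), K2CO3, acetone, 0 °C → rt
Reagents that add atoms: chloromethyl methyl ether, COCCl
Why: Regioselective Williamson-type MOM protection: the C2 hydroxyl is held in a hydrogen bond to the aldehyde, so one equivalent of MOMCl should alkylate the free and more acidic C4 phenol.

**Step 9**
Reactants: 13 2-bromo-1-[4-methoxy-2,3-bis(methoxymethoxy)-5-(3-methylbut-2-enyl)phenyl]ethanone; 15 2-hydroxy-4-(methoxymethoxy)benzaldehyde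
Product: 16 2-{2-[4-methoxy-2,3-bis(methoxymethoxy)-5-(3-methylbut-2-enyl)phenyl]-2-oxoethoxy}-4-(methoxymethoxy)benzaldehyde
Conditions: K2CO3, acetone, rt
Reagents that add atoms: none
Why: Williamson ether synthesis (SN2 of the phenoxide on a reactive α-bromo ketone); mild carbonate at room temperature should keep the product from the base-induced intramolecular aldol (Rap–Stoermer) path to a 2-aroylbenzofuran.

**Step 10**
Reactants: 16 2-{2-[4-methoxy-2,3-bis(methoxymethoxy)-5-(3-methylbut-2-enyl)phenyl]-2-oxoethoxy}-4-(methoxymethoxy)benzaldehyde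
Product: 17 (3S)-3-hydroxy-7-(methoxymethoxy)-3-[4-methoxy-2,3-bis(methoxymethoxy)-5-(3-methylbut-2-enyl)phenyl]chroman-4-one
Conditions: (5aS,10bR)-2-(pentafluorophenyl)-5a,10b-dihydro-4H,6H-indeno[2,1-b][1,2,4]triazolo[4,3-d][1,4]oxazin-2-ium tetrafluoroborate (10 mol %), Et3N (10 mol %), toluene, rt
Reagents that add atoms: none
Why: Intramolecular crossed aldehyde–ketone benzoin reaction under chiral N-heterocyclic carbene catalysis: the carbene turns the aldehyde into a Breslow intermediate that adds 6-exo-trig to the aryl ketone, forming C3–C4 and ring C, and the aminoindanol backbone should direct attack to the Re face of the ketone to set the (3S) tertiary carbinol, which cannot epimerise because C3 bears no hydrogen.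

**Step 11**
Reactants: 17 (3S)-3-hydroxy-7-(methoxymethoxy)-3-[4-methoxy-2,3-bis(methoxymethoxy)-5-(3-methylbut-2-enyl)phenyl]chroman-4-one
Product: 19 (3S)-3-[2,3-dihydroxy-4-methoxy-5-(3-methylbut-2-enyl)phenyl]-3,7-dihydroxychroman-4-one, via tetrakis(trimethylsilyl) ether 18 (not isolated)
Conditions: Me3SiOTf, 2,2′-bipyridyl, MeCN, 0 °C → rt; then H2O, rt
Reagents that add atoms: none
Why: Chemoselective cleavage of aryl MOM ethers with Me3SiOTf–2,2′-bipyridyl: each ArOCH2OMe is converted into ArOSiMe3 (the tertiary alcohol is capped as well) without free Brønsted acid, and water then hydrolyses the O–Si bonds, so the prenyl group and the dehydration-prone tertiary benzylic carbinol should be spared.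

**Compound list**
1 | methyl glycolate | COC(=O)CO | starting material
2 | methyl 2-(methoxymethoxy)acetate | COCOCC(=O)OC | intermediate
3 | 5-methylhex-4-enoic acid | CC(C)=CCCC(=O)O | starting material
4 | 5-methylhex-4-enoyl chloride | CC(C)=CCCC(=O)Cl | intermediate
5 | methyl 2-(methoxymethoxy)-7-methyl-3-oxooct-6-enoate (racemic) | COC(=O)C(OCOC)C(=O)CCC=C(C)C | intermediate
6 | methyl 3-methoxy-2-(methoxymethoxy)-7-methylocta-2,6-dienoate (C2=C3 isomers, both used) | COC(=O)C(OCOC)=C(OC)CCC=C(C)C | intermediate
7 | (3Z)-1,3-dimethoxy-2-(methoxymethoxy)-7-methyl-1-(trimethylsilyloxy)octa-1,3,6-triene (C1=C2 geometry not defined) | COC(O[Si](C)(C)C)=C(OCOC)/C(OC)=C/CC=C(C)C | intermediate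
8 | but-3-yn-2-one | CC(=O)C#C | starting material
9 | 1-[4,6-dimethoxy-5-(methoxymethoxy)-3-(3-methylbut-2-enyl)-6-(trimethylsilyloxy)cyclohexa-1,4-dien-1-yl]ethanone (diastereomer mixture) | CC(=O)C1=CC(CC=C(C)C)C(OC)=C(OCOC)C1(OC)O[Si](C)(C)C | intermediate
10 | 1-[2-hydroxy-4-methoxy-3-(methoxymethoxy)-5-(3-methylbut-2-enyl)phenyl]ethanone | CC(=O)c1cc(CC=C(C)C)c(OC)c(OCOC)c1O | intermediate
11 | 1-[4-methoxy-2,3-bis(methoxymethoxy)-5-(3-methylbut-2-enyl)phenyl]ethanone | CC(=O)c1cc(CC=C(C)C)c(OC)c(OCOC)c1OCOC | intermediate
12 | trimethyl({1-[4-methoxy-2,3-bis(methoxymethoxy)-5-(3-methylbut-2-enyl)phenyl]ethenyl}oxy)silane | C=C(O[Si](C)(C)C)c1cc(CC=C(C)C)c(OC)c(OCOC)c1OCOC | intermediate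
13 | 2-bromo-1-[4-methoxy-2,3-bis(methoxymethoxy)-5-(3-methylbut-2-enyl)phenyl]ethanone | BrCC(=O)c1cc(CC=C(C)C)c(OC)c(OCOC)c1OCOC | intermediate
14 | 2,4-dihydroxybenzaldehyde | O=Cc1ccc(O)cc1O | starting material
15 | 2-hydroxy-4-(methoxymethoxy)benzaldehyde | O=Cc1ccc(OCOC)cc1O | intermediate
16 | 2-{2-[4-methoxy-2,3-bis(methoxymethoxy)-5-(3-methylbut-2-enyl)phenyl]-2-oxoethoxy}-4-(methoxymethoxy)benzaldehyde | O=Cc1ccc(OCOC)cc1OCC(=O)c1cc(CC=C(C)C)c(OC)c(OCOC)c1OCOC | intermediate
17 | (3S)-3-hydroxy-7-(methoxymethoxy)-3-[4-methoxy-2,3-bis(methoxymethoxy)-5-(3-methylbut-2-enyl)phenyl]chroman-4-one | COc1c(CC=C(C)C)cc([C@]2(O)COc3cc(OCOC)ccc3C2=O)c(OCOC)c1OCOC | intermediate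
18 | (3S)-3-[4-methoxy-5-(3-methylbut-2-enyl)-2,3-bis(trimethylsilyloxy)phenyl]-3,7-bis(trimethylsilyloxy)chroman-4-one | COc1c(CC=C(C)C)cc([C@]2(O[Si](C)(C)C)COc3cc(O[Si](C)(C)C)ccc3C2=O)c(O[Si](C)(C)C)c1O[Si](C)(C)C | intermediate
19 | (3S)-3-[2,3-dihydroxy-4-methoxy-5-(3-methylbut-2-enyl)phenyl]-3,7-dihydroxychroman-4-one | COc1c(CC=C(C)C)cc([C@]2(O)COc3cc(O)ccc3C2=O)c(O)c1O | target

**Step count and risks**
Total steps: 11. Longest linear sequence: 10 steps (steps 1–7 and 9–11, from methyl glycolate 1).

Steps most likely to fail: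

1. Step 5. The nucleophilic ketene acetal may add to the ynone in conjugate fashion without closing the ring, the ynone may oligomerise, or aromatisation may expel the silyloxy group in place of methanol. The fallback sets out from diene 7 and replaces the alkyne by an alkene dienophile with oxidative aromatisation. Thermal cycloaddition of 7 with methyl vinyl ketone (toluene, rt → 60 °C) should give the silyl ketal cycloadduct 1-[2,4-dimethoxy-3-(methoxymethoxy)-5-(3-methylbut-2-enyl)-2-(trimethylsilyloxy)cyclohex-3-en-1-yl]ethanone F1. Dilute acid then unmasks the ring ketone to give the enolised β-diketone 6-acetyl-3-methoxy-2-(methoxymethoxy)-4-(3-methylbut-2-enyl)cyclohex-2-en-1-one F2, in which the C2' oxygen is fixed as a carbonyl. Dehydrogenation with 2,3-dichloro-5,6-dicyano-1,4-benzoquinone in dioxane should aromatise F2, and the route is rejoined at 10.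

2. Step 10. Facial discrimination may be poor at the ortho-disubstituted aryl ketone, addition of the Breslow intermediate to this hindered ketone may be slow, and base-induced aldol cyclisation may take over. The fallback sets out from 16 and gives up catalyst control for resolution. A small achiral carbene (3-benzyl-5-(2-hydroxyethyl)-4-methylthiazolium chloride, Et3N, t-BuOH, 40 °C) should close ring C to the racemic carbinol rac-3-hydroxy-7-(methoxymethoxy)-3-[4-methoxy-2,3-bis(methoxymethoxy)-5-(3-methylbut-2-enyl)phenyl]chroman-4-one F3. Preparative chromatography on an amylose tris(3,5-dimethylphenylcarbamate) phase then separates the enantiomers; the unwanted (3R)-enantiomer of 17 F4 is set aside and the (3S)-enantiomer rejoins the route at 17.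

3. Step 7. Electrophilic bromine may attack the prenyl double bond or the free C6' position of ring B, or the ketone may be brominated twice. The fallback sets out from 11 and avoids halogen altogether. The potassium enolate (KN(SiMe3)2, THF, −78 °C) is hydroxylated with 3-phenyl-2-(phenylsulfonyl)oxaziridine (Davis oxidation) to 2-hydroxy-1-[4-methoxy-2,3-bis(methoxymethoxy)-5-(3-methylbut-2-enyl)phenyl]ethanone F5. Mitsunobu etherification of F5 with phenol 15 (PPh3, diisopropyl azodicarboxylate, THF, 0 °C → rt) should give the aryl ether directly, and the route is rejoined at 16.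

**Further compounds**
F1 | step 5 | 1-[2,4-dimethoxy-3-(methoxymethoxy)-5-(3-methylbut-2-enyl)-2-(trimethylsilyloxy)cyclohex-3-en-1-yl]ethanone | CC(=O)C1CC(CC=C(C)C)C(OC)=C(OCOC)C1(OC)O[Si](C)(C)C
F2 | step 5 | 6-acetyl-3-methoxy-2-(methoxymethoxy)-4-(3-methylbut-2-enyl)cyclohex-2-en-1-one | CC(=O)C1CC(CC=C(C)C)C(OC)=C(OCOC)C1=O
F3 | step 10 | rac-3-hydroxy-7-(methoxymethoxy)-3-[4-methoxy-2,3-bis(methoxymethoxy)-5-(3-methylbut-2-enyl)phenyl]chroman-4-one | COc1c(CC=C(C)C)cc(C2(O)COc3cc(OCOC)ccc3C2=O)c(OCOC)c1OCOC
F4 | step 10 | (3R)-3-hydroxy-7-(methoxymethoxy)-3-[4-methoxy-2,3-bis(methoxymethoxy)-5-(3-methylbut-2-enyl)phenyl]chroman-4-one | COc1c(CC=C(C)C)cc([C@@]2(O)COc3cc(OCOC)ccc3C2=O)c(OCOC)c1OCOC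
F5 | step 7 | 2-hydroxy-1-[4-methoxy-2,3-bis(methoxymethoxy)-5-(3-methylbut-2-enyl)phenyl]ethanone | OCC(=O)c1cc(CC=C(C)C)c(OC)c(OCOC)c1OCOC
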